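We want one constant.

| flask | starting material | reagent | free catalyst | time |
|---|---|---|---|---|
| Tuesday's | 0.600 M | 0.600 M | 0.0480 M |  |
| Sunday's | 0.360 M | 0.360 M | 0.0480 M |  |
| Wednesday's | 0.600 M | 1.20 M | 0.0480 M |  |
| Friday's | 0.600 M | 0.600 M | 0.0960 M |  |
| Monday's | 0.240 M | 0.600 M | 0.0480 M | 3.6 min |

- Tuesday's run (time / min: [product] / M): 0.16: 0.031; 0.49: 0.118; 0.93: 0.207; 1.5: 0.299; 2.1: 0.376; 2.8: 0.441; 3.6: 0.495
- Sunday's run (time / min: [product] / M): 0.16: 0.021; 0.49: 0.073; 0.93: 0.130; 1.5: 0.182; 2.1: 0.237; 2.8: 0.265; 3.6: 0.307
- Wednesday's run (time / min: [product] / M): 0.16: 0.032; 0.49: 0.109; 0.93: 0.185; 1.5: 0.273; 2.1: 0.340; 2.8: 0.406; 3.6: 0.472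
- Friday's run (time / min: [product] / M): 0.16: 0.067; 0.49: 0.203; 0.93: 0.335; 1.5: 0.451; 2.1: 0.524; 2.8: 0.557; 3.6: 0.582

(scatter of a reading: 0.003 M)

* reaction order in [starting material] at the outset, round the charge of the Tuesday's run, defined at two percent of the starting material turned into product (one fixed amount of product, the same in the runs compared)
* reaction order in [free catalyst] at the outset, round the charge of the Tuesday's run, defined at two percent of the starting material turned into product
* the Sunday's run starts with 0.240 M less of starting material and of reagent than the Tuesday's run, and with no product. Compared where both hold the same amount of starting material, once fifteen percent of what the Sunday's run was charged with has turned into product, is the Sunday's run faster, slower or alike (within a tenth)?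
* product in the Monday's run at 3.6 min, as a share of the starting material charged

- Overall: starting material + reagent -> product, with free catalyst as catalyst.
- Constant volume, constant temperature.
- The analysis sees a species whether free or bound.
- "The second partner" is reagent.
- An order is taken over about fifteen percent of the charge, up and down.

If product grows so that a fixed share of what remains reacts each minute, one constant describes a whole curve, whatever the charge. From Tuesday's last reading we get 0.484 min⁻¹ for the fall constant, the natural logarithm of the charge of starting material over charge less product, divided by the time.

Does it depend on the charge? Sunday's charge of starting material and of reagent is 0.600 of Tuesday's, yet its last reading gives 0.532 min⁻¹, a ratio of 1.10. So we read each fall as nearly a fixed share per minute and reckon an order near 1 in starting material. At equal starting material that same ratio puts Sunday's rate and Tuesday's at the edge of alike.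

Then does the reagent matter? Wednesday's run charges twice the reagent of Tuesday's, and its constant reads 0.429 min⁻¹, lower than Tuesday's, a ratio of 0.886. Friday's run, with twice the free catalyst, reads a ratio of 2.01, so we reckon an order near 1 in free catalyst as well.

Monday's run has Tuesday's reagent and less starting material than Tuesday's, and with an order near 1 in starting material we reckon that this leaves the constant as it is, so we keep Tuesday's constant. Over 3.6 min in Monday's run it gives 82.5% of the charge as product.

The forecast, a separate estimate, gives an order of 1 in starting material and of 1 in free catalyst, calls the Sunday comparison alike and puts Monday's run at 82%, on the ground that “The runs follow a rate that is close to first order in starting material”.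

    free catalyst + starting material → loaded catalyst + by-product (14.82 M⁻¹ min⁻¹)
    loaded catalyst + reagent → product + free catalyst (75.00 M⁻¹ min⁻¹)
    starting material + reagent ⇌ idle substrate-reagent adduct, settled at all times (0.7600 M⁻¹)

Monday's run gives 84.0%, and the Sunday comparison comes out alike, with a rate ratio of 1.0. At the outset, though, the orders are 0.74 in starting material and 0.86 in free catalyst, both lower than our reckoned 1. Read back from the result, Monday's fall constant is 0.509 min⁻¹, against Tuesday's 0.484 min⁻¹. Carried to Sunday's run, Tuesday's constant puts half of the charge as product at 1.43 min, and Sunday's run reached it at 1.44 min.

(The numbers in the tables are simulated for substances that don't exist; noise was put on by code.)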